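**Retrosynthetic overview**
1. The target is the cis-(2S,3R)-2,3-diaryl-2,3-dihydrobenzofuran. It is released last from benzyl-type ethers by neutral hydrogenolysis, so the kinetically formed cis ring never meets acid or base.
2. Rings: the four benzene rings are bought. The only ring made is the dihydrofuran ring (O1–C2–C3–C3a–C7a), closed late through the C2–C3 bond by an enantioselective Rh(II) 1,5-C–H insertion of a diaryl carbene (C3) into the O1–CH2–aryl ether, which sets C2 and C3 together.
3. The carbene precursor, a diaryl ketone, is cut at C4–CH2 and at C3a–C3. This gives a three-component aryne coupling of a 2-arylethyl Grignard reagent, a 3,5-dialkoxybenzyne and 3,5-bis(benzyloxy)benzaldehyde.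
4. Enabling feature: ring A (C3a–C4–C5–C6–C7–C7a) carries O1 on C7a, C3 on C3a and the side-chain CH2 on C4, three adjacent carbons, with its second oxygen on C6, meta to C7a. This is the addition pattern of the aryne C3a≡C4, whose C7a oxygen sends a carbon nucleophile to C4 and the metal to C3a.
5. Because the two ring-A oxygens are meta to each other, the aryne precursor comes from symmetric 5-bromoresorcinol bearing two identical 4-(benzyloxy)benzyl ethers. The one on O1 becomes C2 and its aryl ring; the one on the C6 oxygen is a protecting group.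

Key step: step 4

Assumption: the target SMILES decodes as the cis-(2S,3R) isomer (both aryl groups on one face of the dihydrofuran ring), and the antipode of the Rh2(PTAD)4 catalyst that leads to it is chosen by trial, the two being equally available (benzofuran numbering O1, C2, C3, C3a, C4–C7, C7a is used throughout).

Step 1
Reactants: 1 5-bromobenzene-1,3-diol; 2 4-(benzyloxy)benzyl chloride (2 equiv)
Product: 3 1-bromo-3,5-bis{[4-(benzyloxy)benzyl]oxy}benzene
Conditions: K2CO3, DMF, 60 °C
Reagents that add atoms: none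
Why: Williamson ether synthesis, in which both phenoxides of the symmetric diol are alkylated by the reactive benzylic chloride while the aryl bromide is inert to carbonate.

Step 2
Reactants: 3 1-bromo-3,5-bis{[4-(benzyloxy)benzyl]oxy}benzene
Product: 4 1-bromo-2-iodo-3,5-bis{[4-(benzyloxy)benzyl]oxy}benzene
Conditions: NIS, MeCN/CH2Cl2, rt, dark
Reagents that add atoms: N-iodosuccinimide, O=C1CCC(=O)N1I
Why: Electrophilic aromatic iodination, in which the resorcinol diether ring is by far the most activated arene and is attacked at C2/C6 (equivalent by symmetry, ortho to one ether and para to the other) rather than at C4, which is crowded by two bulky benzylic ethers.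

Step 3
Reactants: 5 1-(benzyloxy)-4-(2-bromoethyl)benzene
Product: 6 2-[4-(benzyloxy)phenyl]ethylmagnesium bromide (THF solution, titrated and used as such)
Conditions: Mg turnings, THF, rt → 40 °C, slow addition
Reagents that add atoms: magnesium, [Mg]
Why: Grignard reagent formation by magnesium insertion into a primary alkyl bromide, with the aryl benzyl ether inert and slow addition limiting Wurtz coupling.

Step 4
Reactants: 4 1-bromo-2-iodo-3,5-bis{[4-(benzyloxy)benzyl]oxy}benzene; 6 2-[4-(benzyloxy)phenyl]ethylmagnesium bromide; 7 3,5-bis(benzyloxy)benzaldehyde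
Product: 12 [3,5-bis(benzyloxy)phenyl](2-{2-[4-(benzyloxy)phenyl]ethyl}-4,6-bis{[4-(benzyloxy)benzyl]oxy}phenyl)methanol (racemic), via bromoarylmagnesium chloride 8 (not isolated), via 3,5-dialkoxybenzyne 9 (not isolated), via arylmagnesium bromide 10 (not isolated), via bromomagnesium alkoxide 11 (not isolated)
Conditions: iPrMgCl·LiCl, THF, −30 °C; then 6 (2 equiv), −30 → 55 °C; then 7 (2.5 equiv), 0 °C → rt; aq NH4Cl
Reagents that add atoms: none
Why: Iodine–magnesium exchange at the C–I bond of 4 (activated by the flanking bromine and ether oxygen, C–Br untouched) gives 8, which on warming loses MgBrCl to the aryne 9 (C3a≡C4); 6 then adds its CH2 carbon to C4 and leaves magnesium on C3a in 10, and this aryl Grignard reagent is captured by aldehyde 7, so the C4–CH2 and C3a–C3 bonds form in one flask and all 28 carbons and all six oxygens of the target are in place. The closest known reaction type is the tandem addition of alkyllithium or alkylmagnesium reagents to 3-alkoxybenzynes generated from 1,2-dihaloarenes, followed by electrophilic quench of the ortho-metalated adduct. No ring is closed, and the only new stereocentre (the carbinol carbon) forms without control as a racemate and is erased in step 5. The regioselectivity needed (carbon nucleophile at C4, metal at C3a) is secured by the C7a alkoxy group next to the triple bond, whose inductive pull distorts the aryne so that the distal carbon is the electrophilic one and the carbanion develops ortho to oxygen. Because 4 derives from a symmetric diether only one aryne can form, and the excess of the unhindered primary Grignard reagent should outcompete the di-ortho-substituted species 8 and 10 for it. The excess of 6 is consumed by the surplus of 7, and its adduct is removed by chromatography.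

Step 5
Reactants: 12 the racemic diaryl carbinol
Product: 13 [3,5-bis(benzyloxy)phenyl](2-{2-[4-(benzyloxy)phenyl]ethyl}-4,6-bis{[4-(benzyloxy)benzyl]oxy}phenyl)methanone
Conditions: Dess–Martin periodinane, CH2Cl2, rt
Reagents that add atoms: none
Why: Dess–Martin oxidation of a doubly benzylic secondary alcohol under nearly neutral conditions that leave the six benzylic ethers untouched and remove the uncontrolled stereocentre.

Step 6
Reactants: 13 the diaryl ketone
Product: 14 hydrazone of 13 (E/Z mixture, both usable)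
Conditions: N2H4·H2O (large excess), AcOH (cat.), n-BuOH, 120 °C, sealed tube
Reagents that add atoms: hydrazine (as hydrate), NN
Why: Hydrazone condensation, in which the small alpha-effect nucleophile in large excess and with heat should overcome the shielding by the 2,6-disubstituted ring, the same shielding suppresses azine formation, and the absence of strong base excludes Wolff–Kishner reduction.

Step 7
Reactants: 14 the hydrazone
Product: 16 (2S,3R)-2-[4-(benzyloxy)phenyl]-3-[3,5-bis(benzyloxy)phenyl]-6-{[4-(benzyloxy)benzyl]oxy}-4-{2-[4-(benzyloxy)phenyl]ethyl}-2,3-dihydro-1-benzofuran (cis), via diaryldiazomethane 15 (not isolated)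
Conditions: MnO2, CH2Cl2, rt, filtration; filtrate added to Rh2(PTAD)4 (1 mol%, using the enantiomer that gives 16), CH2Cl2, 0 °C → rt
Reagents that add atoms: none
Why: MnO2 dehydrogenation of the hydrazone followed by Rh(II)-catalysed enantioselective intramolecular 1,5-C–H insertion of a donor/donor (diaryl) carbene, a reaction type established for 2-(benzyloxy)benzophenone-derived diazo compounds, closes the C2–C3 bond and sets both stereocentres at once, the absolute sense through the chiral carboxylate pocket and the cis relation as the kinetic result of hydride shift and rapid C–C collapse, while the ether C–H bond, activated by O1 and the 4-alkoxyphenyl ring, should be preferred over the merely benzylic CH2 of the C4 side chain.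

Step 8
Reactants: 16 the protected cis-dihydrobenzofuran
Product: 17 5-[(2S,3R)-6-hydroxy-2-(4-hydroxyphenyl)-4-[2-(4-hydroxyphenyl)ethyl]-2,3-dihydro-1-benzofuran-3-yl]benzene-1,3-diol (target)
Conditions: H2 (1 atm), Pd/C (neutral, prewashed), EtOAc/EtOH, rt, stopped at full debenzylation
Reagents that add atoms: none
Why: Catalytic hydrogenolysis cleaves the six unhindered primary benzylic C–O bonds faster than the hindered secondary C2–O1 bond of the ring, and the neutral medium prevents C2–O1 ionisation, so the cis-(2S,3R) configuration is retained.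

**Compound list**
1 | 5-bromobenzene-1,3-diol | Oc1cc(O)cc(Br)c1 | starting material
2 | 4-(benzyloxy)benzyl chloride | ClCc1ccc(OCc2ccccc2)cc1 | starting material
3 | 1-bromo-3,5-bis{[4-(benzyloxy)benzyl]oxy}benzene | Brc1cc(OCc2ccc(OCc3ccccc3)cc2)cc(OCc2ccc(OCc3ccccc3)cc2)c1 | intermediate
4 | 1-bromo-2-iodo-3,5-bis{[4-(benzyloxy)benzyl]oxy}benzene | Brc1cc(OCc2ccc(OCc3ccccc3)cc2)cc(OCc2ccc(OCc3ccccc3)cc2)c1I | intermediate
5 | 1-(benzyloxy)-4-(2-bromoethyl)benzene | BrCCc1ccc(OCc2ccccc2)cc1 | starting material
6 | 2-[4-(benzyloxy)phenyl]ethylmagnesium bromide | Br[Mg]CCc1ccc(OCc2ccccc2)cc1 | intermediate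
7 | 3,5-bis(benzyloxy)benzaldehyde | O=Cc1cc(OCc2ccccc2)cc(OCc2ccccc2)c1 | starting material
8 | 2-bromo-4,6-bis{[4-(benzyloxy)benzyl]oxy}phenylmagnesium chloride | Brc1cc(OCc2ccc(OCc3ccccc3)cc2)cc(OCc2ccc(OCc3ccccc3)cc2)c1[Mg]Cl | intermediate
9 | 3,5-bis{[4-(benzyloxy)benzyl]oxy}benzyne | C1#CC(OCc2ccc(OCc3ccccc3)cc2)=CC(OCc2ccc(OCc3ccccc3)cc2)=C1 | intermediate
10 | (2-{2-[4-(benzyloxy)phenyl]ethyl}-4,6-bis{[4-(benzyloxy)benzyl]oxy}phenyl)magnesium bromide | Br[Mg]c1c(CCc2ccc(OCc3ccccc3)cc2)cc(OCc2ccc(OCc3ccccc3)cc2)cc1OCc1ccc(OCc2ccccc2)cc1 | intermediate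
11 | bromomagnesium alkoxide of 12 (racemic) | Br[Mg]OC(c1cc(OCc2ccccc2)cc(OCc2ccccc2)c1)c1c(CCc2ccc(OCc3ccccc3)cc2)cc(OCc2ccc(OCc3ccccc3)cc2)cc1OCc1ccc(OCc2ccccc2)cc1 | intermediate
12 | [3,5-bis(benzyloxy)phenyl](2-{2-[4-(benzyloxy)phenyl]ethyl}-4,6-bis{[4-(benzyloxy)benzyl]oxy}phenyl)methanol (racemic) | OC(c1cc(OCc2ccccc2)cc(OCc2ccccc2)c1)c1c(CCc2ccc(OCc3ccccc3)cc2)cc(OCc2ccc(OCc3ccccc3)cc2)cc1OCc1ccc(OCc2ccccc2)cc1 | intermediate
13 | [3,5-bis(benzyloxy)phenyl](2-{2-[4-(benzyloxy)phenyl]ethyl}-4,6-bis{[4-(benzyloxy)benzyl]oxy}phenyl)methanone | O=C(c1cc(OCc2ccccc2)cc(OCc2ccccc2)c1)c1c(CCc2ccc(OCc3ccccc3)cc2)cc(OCc2ccc(OCc3ccccc3)cc2)cc1OCc1ccc(OCc2ccccc2)cc1 | intermediate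
14 | hydrazone of 13 (E/Z mixture) | NN=C(c1cc(OCc2ccccc2)cc(OCc2ccccc2)c1)c1c(CCc2ccc(OCc3ccccc3)cc2)cc(OCc2ccc(OCc3ccccc3)cc2)cc1OCc1ccc(OCc2ccccc2)cc1 | intermediate
15 | diaryldiazomethane derived from 14 | [N-]=[N+]=C(c1cc(OCc2ccccc2)cc(OCc2ccccc2)c1)c1c(CCc2ccc(OCc3ccccc3)cc2)cc(OCc2ccc(OCc3ccccc3)cc2)cc1OCc1ccc(OCc2ccccc2)cc1 | intermediate
16 | (2S,3R)-2-[4-(benzyloxy)phenyl]-3-[3,5-bis(benzyloxy)phenyl]-6-{[4-(benzyloxy)benzyl]oxy}-4-{2-[4-(benzyloxy)phenyl]ethyl}-2,3-dihydro-1-benzofuran (cis) | C(c1ccccc1)Oc1ccc(CCc2cc(OCc4ccc(OCc5ccccc5)cc4)cc3c2[C@@H](c2cc(OCc4ccccc4)cc(OCc4ccccc4)c2)[C@@H](c2ccc(OCc4ccccc4)cc2)O3)cc1 | intermediate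
17 | 5-[(2S,3R)-6-hydroxy-2-(4-hydroxyphenyl)-4-[2-(4-hydroxyphenyl)ethyl]-2,3-dihydro-1-benzofuran-3-yl]benzene-1,3-diol | Oc1ccc(CCc2cc(O)cc3c2[C@@H](c2cc(O)cc(O)c2)[C@@H](c2ccc(O)cc2)O3)cc1 | target

**Total step count:** 8.
**Longest linear sequence:** 7 steps (1 → 3 → 4 → 12 → 13 → 14 → 16 → 17; step 3 is the side branch).

**Steps most likely to fail**

Step 4. Three things may go wrong:
- Loss of MgBrCl from 8 may need temperatures at which the organomagnesium species degrade.
- The aryne may be consumed by 8 or 10 (biaryl formation) instead of by 6.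
- 10 may be protonated before it is captured.

The fallback sets out from 3 and 6 and returns to the route at 10. Compound 6 is transmetalated with ZnBr2 (THF, 0 °C) to 2-[4-(benzyloxy)phenyl]ethylzinc bromide F1. Negishi coupling of F1 with 3 (Pd(OAc)2/SPhos, THF, 50 °C) forms the same aryl–CH2 bond by conventional cross-coupling and gives the 5-(2-arylethyl)resorcinol diether F2. NIS (MeCN/CH2Cl2, rt) iodinates one of the two equivalent positions between the side chain and an ether group, giving the aryl iodide F3. Iodine–magnesium exchange with iPrMgBr (THF, 0 °C) then gives 10, which is treated with 7 and worked up as in step 4.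

Step 6. Addition of hydrazine to a carbonyl group shielded above and below by the 2,6-disubstituted ring may stall before useful conversion. The fallback sets out from 13 and returns at 14. Thionation with Lawesson's reagent (toluene, 110 °C) gives the diaryl thioketone F4. Its longer and more electrophilic C=S bond should react with hydrazine hydrate at room temperature (THF/EtOH) to give 14.

Step 7. Three things may go wrong:
- The carbene carbon lies between two ortho substituents, so rhodium carbene formation may be slow.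
- Insertion into the ArCH2 C–H bond of the C4 side chain (five-membered carbocycle formation) may compete with insertion into the ether C–H bond.
- Facial selectivity may be eroded.

The fallback sets out from 13 and returns at 17. Base-induced 5-exo-trig addition of the O1-benzylic carbanion to the ketone (KOtBu, DMF, rt) gives the 3-hydroxy-2,3-dihydrobenzofuran F5. Mild acid (PPTS, toluene, 60 °C) dehydrates F5 to the 2,3-diarylbenzofuran F6. Heterogeneous hydrogenation (H2, 50 bar, Pd/C, EtOAc/EtOH, 50 °C) adds hydrogen to one face of C2=C3 (syn addition, hence cis) and removes all benzylic ethers. This gives racemic cis material, that is 17 together with its (2R,3S) enantiomer F7. The two are separated by preparative chromatography on a chiral stationary phase.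

**Further compounds**
F1 | step 4 | 2-[4-(benzyloxy)phenyl]ethylzinc bromide | Br[Zn]CCc1ccc(OCc2ccccc2)cc1
F2 | step 4 | 1-{2-[4-(benzyloxy)phenyl]ethyl}-3,5-bis{[4-(benzyloxy)benzyl]oxy}benzene | c1(CCc2ccc(OCc3ccccc3)cc2)cc(OCc2ccc(OCc3ccccc3)cc2)cc(OCc2ccc(OCc3ccccc3)cc2)c1
F3 | step 4 | 1-{2-[4-(benzyloxy)phenyl]ethyl}-2-iodo-3,5-bis{[4-(benzyloxy)benzyl]oxy}benzene | Ic1c(CCc2ccc(OCc3ccccc3)cc2)cc(OCc2ccc(OCc3ccccc3)cc2)cc1OCc1ccc(OCc2ccccc2)cc1
F4 | step 6 | [3,5-bis(benzyloxy)phenyl](2-{2-[4-(benzyloxy)phenyl]ethyl}-4,6-bis{[4-(benzyloxy)benzyl]oxy}phenyl)methanethione | S=C(c1cc(OCc2ccccc2)cc(OCc2ccccc2)c1)c1c(CCc2ccc(OCc3ccccc3)cc2)cc(OCc2ccc(OCc3ccccc3)cc2)cc1OCc1ccc(OCc2ccccc2)cc1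
F5 | step 7 | 2-[4-(benzyloxy)phenyl]-3-[3,5-bis(benzyloxy)phenyl]-6-{[4-(benzyloxy)benzyl]oxy}-4-{2-[4-(benzyloxy)phenyl]ethyl}-2,3-dihydro-1-benzofuran-3-ol (racemic, diastereomer mixture) | OC1(c2cc(OCc3ccccc3)cc(OCc3ccccc3)c2)C(c2ccc(OCc3ccccc3)cc2)Oc2cc(OCc3ccc(OCc4ccccc4)cc3)cc(CCc3ccc(OCc4ccccc4)cc3)c21
F6 | step 7 | 2-[4-(benzyloxy)phenyl]-3-[3,5-bis(benzyloxy)phenyl]-6-{[4-(benzyloxy)benzyl]oxy}-4-{2-[4-(benzyloxy)phenyl]ethyl}-1-benzofuran | c1(-c2ccc(OCc3ccccc3)cc2)oc2cc(OCc3ccc(OCc4ccccc4)cc3)cc(CCc3ccc(OCc4ccccc4)cc3)c2c1-c1cc(OCc2ccccc2)cc(OCc2ccccc2)c1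
F7 | step 7 | 5-[(2R,3S)-6-hydroxy-2-(4-hydroxyphenyl)-4-[2-(4-hydroxyphenyl)ethyl]-2,3-dihydro-1-benzofuran-3-yl]benzene-1,3-diol (enantiomer of 17) | Oc1ccc(CCc2cc(O)cc3c2[C@H](c2cc(O)cc(O)c2)[C@H](c2ccc(O)cc2)O3)cc1
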